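**Retrosynthetic overview**

1. Feature (ent-kaurane numbering): the bicyclo[3.2.1]octane made of ring C (C8, C9, C11, C12, C13, C14) and the bridge C15–C16, with oxygen on C16 and C17, the formyl carbon C7 on C8, and ring B open between C6 and C7.
2. Key disconnection: C8–C14, C12–C13 and C16–O are formed together from a ring C cyclohexane (C8, C9, C11, C12, C16, C15) that carries a C8 spiro-epoxide (C7–O) and, on C16, a vinyl group (C13=C14) and CH2OBoc (C17).
3. C9–C10 comes from an anionic oxy-Cope rearrangement of the (6R)-carbinol C10=C5–C6(O)–C7–C8=C9. It also cuts C6–C7, leaving C6 as an aldehyde (held with the C19 carboxyl as a pseudo-acid) and C8=C7 as the exo-methylene for the epoxide.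
4. Fragments: ring A enal ester 11 (C4 by auxiliary-controlled methylation) and ring C allyl chloride 23 (C16 by copper-catalysed asymmetric vinyl addition), joined at C6–C7 by an allylbarium addition.
5. Ring order: rings A and C enter as six-membered carbocycles, ring B is never closed, ring D and the reshaped ring C arise in step 21. End game: oxidation at C7, then hydrolysis of acylal and carbonate.

Key step: step 21

Remark 1: all coupled intermediates carry ent-kaurane atom numbers.
Remark 2: the 6-oxo-19-oic acid unit of the target is in ring–chain equilibrium with its 6-hydroxy-19,6-olide; the target is written open-chain. In 32–40 the C6/C19 pair is carried as this cyclic hemiacylal or its acetate (C6 an epimer mixture that vanishes in step 23). An ester on C6–O could not be removed beside the cyclic carbonate, and a hindered C19 alkyl ester could not be hydrolysed beside the dialdehyde.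
Remark 3: in step 2 the sense of the enamine alkylation depends on the auxiliary antipode and the lithium-coordinating additive; the combination that gives (R)-6 is used.

**Route**

Step 1
Reactants: 1 methyl 2-oxocyclohexane-1-carboxylate; 2 tert-butyl L-valinate
Product: 3 methyl 2-{[(2S)-1-tert-butoxy-3-methyl-1-oxobutan-2-yl]amino}cyclohex-1-ene-1-carboxylate
Conditions: AcOH (cat.), 4 Å molecular sieves, toluene, 80 °C
Reagents that add atoms: none
Why: Condensation of the β-keto ester with the amino ester (enamine formation) gives the hydrogen-bonded enamino ester; no stereocentre is made.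

Step 2
Reactants: 3 chiral enamino ester
Product: 6 methyl (1R)-1-methyl-2-oxocyclohexane-1-carboxylate, via lithium aza-enolate 4 (not isolated), via methylated ketimine 5 (not isolated)
Conditions: LiN(iPr)2, toluene, HMPA, −78 °C; MeI, −78 → −20 °C; then 1 M aq. HCl, rt
Reagents that add atoms: iodomethane (CI); water (O)
Why: Koga-type alkylation of the chelated lithiated enamine: the valine side chain and the additive fix the face of C-methylation so that C4 becomes (R), and acid hydrolysis of the ketimine frees the ketone and the auxiliary.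

Step 3
Reactants: 6 (R)-keto ester
Product: 8 methyl (1R)-1,3-dimethyl-2-oxocyclohexane-1-carboxylate (C3 epimer mixture), via lithium enolate 7 (not isolated)
Conditions: LiN(iPr)2, THF, −78 °C; MeI, −78 → 0 °C
Reagents that add atoms: iodomethane (CI)
Why: Enolate alkylation; only C10 carries α-hydrogens, and the new methine centre is erased in step 4.

Step 4
Reactants: 8 dimethyl keto ester
Product: 10 methyl (1R)-1,3-dimethyl-2-{[(trifluoromethyl)sulfonyl]oxy}cyclohex-2-ene-1-carboxylate, via potassium enolate 9 (not isolated)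
Conditions: KN(SiMe3)2, THF, −78 → 0 °C; PhNTf2
Reagents that add atoms: N-phenylbis(trifluoromethanesulfonimide) (O=S(=O)(N(c1ccccc1)S(=O)(=O)C(F)(F)F)C(F)(F)F)
Why: Enol triflate formation; the only possible enolate (C5=C10) is O-sulfonylated and C4 is untouched.

Step 5
Reactants: 10 enol triflate
Product: 11 methyl (1R)-2-formyl-1,3-dimethylcyclohex-2-ene-1-carboxylate
Conditions: Pd(OAc)2 (cat.), Ph2P(CH2)3PPh2, CO (1 atm), Et3SiH, Et3N, DMF, 70 °C
Reagents that add atoms: carbon monoxide ([C-]#[O+])
Why: Palladium-catalysed reductive carbonylation of the enol triflate (CO insertion, then hydride transfer from the silane) gives the tetrasubstituted enal; C4 is not involved.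

Step 6
Reactants: 12 3-methoxybenzyl alcohol
Product: 15 3-(hydroxymethyl)cyclohex-2-en-1-one, via methoxy diene 13 (not isolated), via unconjugated enone 14 (not isolated)
Conditions: Li, NH3 (l), t-BuOH, THF, −78 → −33 °C; NH4Cl; then 1 M aq. HCl, THF, rt
Reagents that add atoms: water (O)
Why: Birch reduction of the anisole ring (benzylic oxygen shielded as its lithium alkoxide), then acid hydrolysis of the enol ether and conjugation of the double bond.

Step 7
Reactants: 15 hydroxymethyl enone
Product: 16 3-({[tert-butyl(dimethyl)silyl]oxy}methyl)cyclohex-2-en-1-one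
Conditions: TBSCl, imidazole, DMF, rt
Reagents that add atoms: tert-butyldimethylsilyl chloride (C[Si](C)(Cl)C(C)(C)C)
Why: Silylation of the primary alcohol gives an ether that survives the organometallic and basic steps up to step 18.

Step 8
Reactants: 16 silyloxymethyl enone; 17 vinylmagnesium bromide
Product: 19 (3R)-3-({[tert-butyl(dimethyl)silyl]oxy}methyl)-3-ethenylcyclohexan-1-one, via dimethyl(vinyl)alane 18 (not isolated)
Conditions: 17, Me2AlCl, Et2O, −30 °C; then 16, Cu(O2CC4H3S) (10 mol%), phosphoramidite from (S)-BINOL and bis[(R)-1-phenylethyl]amine (11 mol%, antipode if required for R), Et2O, −30 °C; 1 M aq. HCl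
Reagents that add atoms: none
Why: Copper-catalysed asymmetric conjugate addition of an alkenylalane to a β-substituted cyclohexenone: vinyl rather than methyl is transferred, on the face chosen by the chiral copper–phosphoramidite complex, which sets the quaternary centre C16 as (R).

Step 9
Reactants: 19 (R)-ketone
Product: 21 (5R)-5-({[tert-butyl(dimethyl)silyl]oxy}methyl)-5-ethenylcyclohex-1-en-1-yl trifluoromethanesulfonate, via lithium enolate 20 (not isolated)
Conditions: LiN(iPr)2, THF, −78 °C; PhNTf2, −78 → 0 °C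
Reagents that add atoms: N-phenylbis(trifluoromethanesulfonimide) (O=S(=O)(N(c1ccccc1)S(=O)(=O)C(F)(F)F)C(F)(F)F)
Why: Kinetic deprotonation takes the α-methylene remote from the quaternary centre (C9), and O-triflation fixes the C8=C9 enol triflate.

Step 10
Reactants: 21 ring C enol triflate
Product: 22 [(5R)-5-({[tert-butyl(dimethyl)silyl]oxy}methyl)-5-ethenylcyclohex-1-en-1-yl]methanol
Conditions: Pd(PPh3)4 (cat.), LiCl, Bu3SnCH2OH, 1,4-dioxane, 100 °C
Reagents that add atoms: (tributylstannyl)methanol (CCCC[Sn](CCCC)(CCCC)CO)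
Why: Stille coupling transfers the hydroxymethyl group (C7) to C8 with the alkene held at C8=C9.

Step 11
Reactants: 22 allylic alcohol
Product: 23 tert-butyl{[(1R)-3-(chloromethyl)-1-ethenylcyclohex-3-en-1-yl]methoxy}dimethylsilane
Conditions: NCS, PPh3, THF, 0 °C → rt
Reagents that add atoms: N-chlorosuccinimide (O=C1CCC(=O)N1Cl)
Why: Appel-type chlorination of the primary allylic alcohol goes by direct displacement, so chlorine stays on C7.

Step 12
Reactants: 23 ring C allylic chloride; 11 ring A enal ester
Product: 25 methyl (1R)-2-{2-[(5R)-5-({[tert-butyl(dimethyl)silyl]oxy}methyl)-5-ethenylcyclohex-1-en-1-yl]-1-hydroxyethyl}-1,3-dimethylcyclohex-2-ene-1-carboxylate (C6 epimer mixture), via allylbarium chloride 24 (not isolated)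
Conditions: BaI2, lithium biphenylide, THF, rt; 23, −78 °C; then 11, −78 °C; AcOH, −78 °C
Reagents that add atoms: none
Why: Allylbarium reagents add 1,2 to aldehydes through the less substituted allyl terminus without transposition, so C7 bonds to C6 and C8=C9 is kept; the C6 epimer mixture is oxidised next, and the cold acidic quench keeps the alkoxide from closing onto the C19 ester.

Step 13
Reactants: 25 carbinol mixture
Product: 26 methyl (1R)-2-{[(5R)-5-({[tert-butyl(dimethyl)silyl]oxy}methyl)-5-ethenylcyclohex-1-en-1-yl]acetyl}-1,3-dimethylcyclohex-2-ene-1-carboxylate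
Conditions: Dess–Martin periodinane, NaHCO3, CH2Cl2, 0 °C → rt
Reagents that add atoms: none
Why: Buffered Dess–Martin oxidation of the secondary allylic alcohol gives the β,γ-unsaturated ketone without moving the C8=C9 alkene.

Step 14
Reactants: 26 ketone
Product: 28 (3R,7aR)-3-{[(5R)-5-({[tert-butyl(dimethyl)silyl]oxy}methyl)-5-ethenylcyclohex-1-en-1-yl]methyl}-4,7a-dimethyl-5,6,7,7a-tetrahydroisobenzofuran-1(3H)-one, via (6R)-hydroxy ester 27 (not isolated)
Conditions: (S)-1-methyl-3,3-diphenyltetrahydro-1H,3H-pyrrolo[1,2-c][1,3,2]oxazaborole [(S)-Me-CBS, 0.5 equiv], catecholborane, toluene, −78 → −40 °C; then K2CO3, MeOH, rt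
Reagents that add atoms: none
Why: Corey–Bakshi–Shibata reduction: with the tetrasubstituted alkenyl group as the large and the methylene as the small substituent the (S)-catalyst should give the (6R)-carbinol, catecholborane spares the vinyl group, and base closes the γ-lactone onto the C19 ester with retention at C6.

Step 15
Reactants: 28 (6R)-lactone
Product: 29 potassium (1R)-2-{(1R)-2-[(5R)-5-({[tert-butyl(dimethyl)silyl]oxy}methyl)-5-ethenylcyclohex-1-en-1-yl]-1-hydroxyethyl}-1,3-dimethylcyclohex-2-ene-1-carboxylate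
Conditions: KOH (1.05 equiv), THF/MeOH/H2O, 40 °C; evaporate, azeotrope with toluene
Reagents that add atoms: potassium hydroxide ([K+].[OH-])
Why: Saponification of the γ-lactone gives a carboxylate that an alkoxide cannot re-acylate, so the C6 oxygen stays free for the rearrangement; no stereocentre is touched.

Step 16
Reactants: 29 potassium hydroxy carboxylate
Product: 32 pseudo-acid (4R,5S,9R,10S,16R): ring A cis-fused 6-hydroxy-19,6-γ-lactone whose C10 bears CH3 and C9 of a cyclohexane with C8 exo-methylene and C16 vinyl/CH2OTBS (C6 epimer mixture), via dipotassium alkoxide carboxylate 30 (not isolated), via dipotassium enolate carboxylate 31 (not isolated)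
Conditions: KH (3 equiv), THF, 0 → 60 °C; aq. NH4Cl, −78 °C; 1 M aq. HCl to pH 3
Reagents that add atoms: none
Why: Anionic oxy-Cope rearrangement of the 3-oxido-1,5-diene C10=C5–C6(O)–C7–C8=C9 through the chair in which the (6R)-oxygen is pseudo-equatorial (potassium-bridged to the C19 carboxylate, C6–H turned toward the C20 methyl to avoid A(1,3) strain) joins C9 to the face of C10 anti to C19, setting C10 and C9 together, and cuts C6–C7 to leave the C8 exo-methylene; the enolate is protonated at C5 anti to the axial C19 and C20 groups and the aldehyde closes with the cis carboxyl group.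

Step 17
Reactants: 32 pseudo-acid
Product: 33 acetoxy lactone (4R,5S,9R,10S,16R): 32 with the C6 hydroxyl acetylated
Conditions: Ac2O, pyridine, DMAP (cat.), CH2Cl2, 0 °C → rt
Reagents that add atoms: acetic anhydride (CC(=O)OC(C)=O)
Why: Acetylation of the hemiacylal hydroxyl gives an acylal that masks C6 at the aldehyde level and C19 at the acid level with oxygen atoms that are not nucleophilic toward cations.

Step 18
Reactants: 33 acetoxy lactone silyl ether
Product: 34 primary alcohol (4R,5S,9R,10S,16R): 33 with C17–OH free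
Conditions: HF·pyridine, THF, 0 °C → rt
Reagents that add atoms: none
Why: Fluoride cleavage of the primary silyl ether under mildly acidic conditions leaves the acylal and both alkenes intact.

Step 19
Reactants: 34 C17 alcohol; 35 di-tert-butyl dicarbonate
Product: 36 tert-butyl carbonate (4R,5S,9R,10S,16R): 34 with C17–OBoc
Conditions: DMAP (cat.), MeCN, rt
Reagents that add atoms: none
Why: DMAP-catalysed acylation of the neopentyl primary alcohol installs the tert-butyl carbonate that later captures the C16 cation.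

Step 20
Reactants: 36 exo-methylene carbonate
Product: 37 spiro-epoxide (4R,5S,8R,9S,10S,16R): 36 with C8=C7 epoxidised and the epoxide oxygen trans to the C16 vinyl group
Conditions: mCPBA, NaHCO3, CH2Cl2, −20 → 0 °C
Reagents that add atoms: 3-chloroperoxybenzoic acid (OOC(=O)c1cccc(Cl)c1)
Why: Prilezhaev epoxidation: the 1,1-disubstituted exocyclic alkene reacts faster than the vinyl group, and in the chair that keeps the ring A substituent on C9 equatorial the C16 vinyl group is axial and shields one face, so oxygen is delivered anti to it and sets C8.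

Step 21
Reactants: 37 spiro-epoxide
Product: 39 (4R,5S,8R,9S,10S,13R,16R)-6-acetoxy-7-hydroxy-6,7-secokauran-19,6-olide 16,17-cyclic carbonate (ent-kaurane series), via tert-butoxydioxolanylium aluminate 38 (not isolated)
Conditions: MeAlCl2 (3 equiv), CH2Cl2, −78 °C; aq. potassium sodium tartrate
Reagents that add atoms: none
Why: Proposed new method: MeAlCl2 opens the spiro-epoxide at the tertiary carbon C8 while the axial vinyl group on C16, held 1,3-diaxial to C8 because the ring A substituent on C9 stays equatorial, attacks through C14 anti to the departing oxygen; the charge developing at C13 is relieved by a suprafacial 1,2-shift of the antiperiplanar C16–C12 bond (Wagner–Meerwein), and the tertiary C16 cation is captured by the Boc carbonyl oxygen with loss of isobutene. The closest known reactions are Lewis-acid epoxide-initiated cation–olefin cyclisations, the solvolytic beyeranyl-to-kauranyl rearrangement and the capture of cations by tert-butyl carbonates, but their union on a ring B-seco substrate has no precedent. The five-membered carbocycle (C8, C14, C13, C16, C15) closes in a cationic 5-endo mode with respect to the vinyl π bond and the shift turns the cyclohexane into the bicyclo[3.2.1]octane, while the dioxolanone closes 5-exo at C16. C8 is set by inversion because the tether from C16 reaches only the face opposite the C–O bond, C13 by the fixed geometry of the migrating bond, and C16 by carbonate attack anti to the leaving C12 on the exo face. The step needs ring closure to outrun the hydride shift to a C8 aldehyde and the shift to outrun carbonate capture at C13; preorganisation of the vinyl group, the low temperature and the gain from a secondary to a tertiary cation are relied on.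

Step 22
Reactants: 39 C7 alcohol
Product: 40 (4R,5S,8R,9S,10S,13R,16R)-6-acetoxy-7-oxo-6,7-secokauran-19,6-olide 16,17-cyclic carbonate
Conditions: Dess–Martin periodinane, NaHCO3, CH2Cl2, 0 °C → rt
Reagents that add atoms: none
Why: Dess–Martin oxidation of the neopentyl primary alcohol gives the C7 aldehyde on quaternary C8, which cannot epimerise, and leaves carbonate and acylal untouched.

Step 23
Reactants: 40 aldehyde carbonate acylal
Product: 41 (4R,5S,8R,9S,10S,13R,16R)-16,17-dihydroxy-6,7-dioxo-6,7-secokauran-19-oic acid (target)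
Conditions: LiOH, THF/H2O, 0 °C; then 1 M aq. HCl to pH 3, 0 °C
Reagents that add atoms: none
Why: Ester hydrolysis: hydroxide removes the acylal acetate, whose hemiacylal anion opens to the C6 aldehyde and the C19 carboxylate, and cleaves the cyclic carbonate to the 16,17-diol; C5–H lies between two quaternary carbons and should resist enolisation at 0 °C.

**Compound list**

1 | methyl 2-oxocyclohexane-1-carboxylate | COC(=O)C1CCCCC1=O | starting material
2 | tert-butyl L-valinate | CC(C)[C@H](N)C(=O)OC(C)(C)C | starting material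
3 | methyl 2-{[(2S)-1-tert-butoxy-3-methyl-1-oxobutan-2-yl]amino}cyclohex-1-ene-1-carboxylate | COC(=O)C1=C(N[C@@H](C(C)C)C(=O)OC(C)(C)C)CCCC1 | intermediate
4 | N-lithio derivative of 3 (lithium aza-enolate, not isolated) | COC(=O)C1=C(N([Li])[C@@H](C(C)C)C(=O)OC(C)(C)C)CCCC1 | intermediate
5 | methyl (1R)-1-methyl-2-{[(2S)-1-tert-butoxy-3-methyl-1-oxobutan-2-yl]imino}cyclohexane-1-carboxylate (not isolated) | COC(=O)[C@]1(C)CCCCC1=N[C@@H](C(C)C)C(=O)OC(C)(C)C | intermediate
6 | methyl (1R)-1-methyl-2-oxocyclohexane-1-carboxylate | COC(=O)[C@]1(C)CCCCC1=O | intermediate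
7 | lithium (6R)-6-(methoxycarbonyl)-6-methylcyclohex-1-en-1-olate (not isolated) | COC(=O)[C@]1(C)CCCC=C1O[Li] | intermediate
8 | methyl (1R)-1,3-dimethyl-2-oxocyclohexane-1-carboxylate (C3 epimers) | COC(=O)[C@]1(C)CCCC(C)C1=O | intermediate
9 | potassium (6R)-6-(methoxycarbonyl)-2,6-dimethylcyclohex-1-en-1-olate (not isolated) | COC(=O)[C@]1(C)CCCC(C)=C1O[K] | intermediate
10 | methyl (1R)-1,3-dimethyl-2-{[(trifluoromethyl)sulfonyl]oxy}cyclohex-2-ene-1-carboxylate | COC(=O)[C@]1(C)CCCC(C)=C1OS(=O)(=O)C(F)(F)F | intermediate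
11 | methyl (1R)-2-formyl-1,3-dimethylcyclohex-2-ene-1-carboxylate | COC(=O)[C@]1(C)CCCC(C)=C1C=O | intermediate
12 | 3-methoxybenzyl alcohol | COc1cccc(CO)c1 | starting material
13 | (5-methoxycyclohexa-1,4-dien-1-yl)methanol (not isolated) | COC1=CCC=C(CO)C1 | intermediate
14 | 3-(hydroxymethyl)cyclohex-3-en-1-one (not isolated) | O=C1CC(CO)=CCC1 | intermediate
15 | 3-(hydroxymethyl)cyclohex-2-en-1-one | O=C1C=C(CO)CCC1 | intermediate
16 | 3-({[tert-butyl(dimethyl)silyl]oxy}methyl)cyclohex-2-en-1-one | O=C1C=C(CO[Si](C)(C)C(C)(C)C)CCC1 | intermediate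
17 | vinylmagnesium bromide | C=C[Mg]Br | starting material
18 | dimethyl(vinyl)alane (not isolated) | C=C[Al](C)C | intermediate
19 | (3R)-3-({[tert-butyl(dimethyl)silyl]oxy}methyl)-3-ethenylcyclohexan-1-one | O=C1CCC[C@](CO[Si](C)(C)C(C)(C)C)(C=C)C1 | intermediate
20 | lithium (5R)-5-({[tert-butyl(dimethyl)silyl]oxy}methyl)-5-ethenylcyclohex-1-en-1-olate (not isolated) | [Li]OC1=CCC[C@](CO[Si](C)(C)C(C)(C)C)(C=C)C1 | intermediate
21 | (5R)-5-({[tert-butyl(dimethyl)silyl]oxy}methyl)-5-ethenylcyclohex-1-en-1-yl trifluoromethanesulfonate | FC(F)(F)S(=O)(=O)OC1=CCC[C@](CO[Si](C)(C)C(C)(C)C)(C=C)C1 | intermediate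
22 | [(5R)-5-({[tert-butyl(dimethyl)silyl]oxy}methyl)-5-ethenylcyclohex-1-en-1-yl]methanol | OCC1=CCC[C@](CO[Si](C)(C)C(C)(C)C)(C=C)C1 | intermediate
23 | tert-butyl{[(1R)-3-(chloromethyl)-1-ethenylcyclohex-3-en-1-yl]methoxy}dimethylsilane | ClCC1=CCC[C@](CO[Si](C)(C)C(C)(C)C)(C=C)C1 | intermediate
24 | allylbarium chloride from 23 (not isolated) | Cl[Ba]CC1=CCC[C@](CO[Si](C)(C)C(C)(C)C)(C=C)C1 | intermediate
25 | methyl (1R)-2-{2-[(5R)-5-(TBS-oxymethyl)-5-ethenylcyclohex-1-en-1-yl]-1-hydroxyethyl}-1,3-dimethylcyclohex-2-ene-1-carboxylate (C6 epimers) | COC(=O)[C@]1(C)CCCC(C)=C1C(O)CC2=CCC[C@](CO[Si](C)(C)C(C)(C)C)(C=C)C2 | intermediate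
26 | methyl (1R)-2-{[(5R)-5-(TBS-oxymethyl)-5-ethenylcyclohex-1-en-1-yl]acetyl}-1,3-dimethylcyclohex-2-ene-1-carboxylate | COC(=O)[C@]1(C)CCCC(C)=C1C(=O)CC2=CCC[C@](CO[Si](C)(C)C(C)(C)C)(C=C)C2 | intermediate
27 | (6R)-epimer of 25 (not isolated) | COC(=O)[C@]1(C)CCCC(C)=C1[C@H](O)CC2=CCC[C@](CO[Si](C)(C)C(C)(C)C)(C=C)C2 | intermediate
28 | (3R,7aR)-3-{[(5R)-5-(TBS-oxymethyl)-5-ethenylcyclohex-1-en-1-yl]methyl}-4,7a-dimethyl-5,6,7,7a-tetrahydroisobenzofuran-1(3H)-one | CC1=C2[C@@H](CC3=CCC[C@](CO[Si](C)(C)C(C)(C)C)(C=C)C3)OC(=O)[C@]2(C)CCC1 | intermediate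
29 | potassium salt of the (4R,6R,16R)-hydroxy acid from 28 | [K+].[O-]C(=O)[C@]1(C)CCCC(C)=C1[C@H](O)CC2=CCC[C@](CO[Si](C)(C)C(C)(C)C)(C=C)C2 | intermediate
30 | dipotassium alkoxide carboxylate of 29 (not isolated) | [K+].[K+].[O-]C(=O)[C@]1(C)CCCC(C)=C1[C@H]([O-])CC2=CCC[C@](CO[Si](C)(C)C(C)(C)C)(C=C)C2 | intermediate
31 | dipotassium C5=C6 enolate carboxylate after rearrangement (4R,9R,10S,16R; not isolated) | [K+].[K+].C[C@@]1([C@@H]2CC[C@](CO[Si](C)(C)C(C)(C)C)(C=C)CC2=C)CCC[C@@](C)(C(=O)[O-])C1=C[O-] | intermediate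
32 | pseudo-acid (4R,5S,9R,10S,16R): cis-fused 6-hydroxy-19,6-lactone on ring A; C10 bears CH3 and C9 of the cyclohexane with C8=CH2 and C16 vinyl/CH2OTBS | C[C@@]1([C@@H]2CC[C@](CO[Si](C)(C)C(C)(C)C)(C=C)CC2=C)CCC[C@@]3(C)C(=O)OC(O)[C@@H]13 | intermediate
33 | C6 acetate of 32 | C[C@@]1([C@@H]2CC[C@](CO[Si](C)(C)C(C)(C)C)(C=C)CC2=C)CCC[C@@]3(C)C(=O)OC(OC(C)=O)[C@@H]13 | intermediate
34 | C17 alcohol from 33 | C[C@@]1([C@@H]2CC[C@](CO)(C=C)CC2=C)CCC[C@@]3(C)C(=O)OC(OC(C)=O)[C@@H]13 | intermediate
35 | di-tert-butyl dicarbonate | CC(C)(C)OC(=O)OC(=O)OC(C)(C)C | starting material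
36 | C17 tert-butyl carbonate of 34 | C[C@@]1([C@@H]2CC[C@](COC(=O)OC(C)(C)C)(C=C)CC2=C)CCC[C@@]3(C)C(=O)OC(OC(C)=O)[C@@H]13 | intermediate
37 | key-step precursor (4R,5S,8R,9S,10S,16R): C8 spiro-epoxide, C16 vinyl and CH2OBoc, ring A acetoxy lactone | C[C@@]1([C@@H]2CC[C@](COC(=O)OC(C)(C)C)(C=C)C[C@]24CO4)CCC[C@@]3(C)C(=O)OC(OC(C)=O)[C@@H]13 | intermediate
38 | zwitterion: 2-tert-butoxy-1,3-dioxolan-2-ylium on C16/C17 with C7–O–AlMeCl2 aluminate (not isolated) | C[C@@]1([C@@H]2CC[C@@H]4C[C@@]2(CO[Al-](C)(Cl)Cl)C[C@]4(OC(OC(C)(C)C)=[O+]5)C5)CCC[C@@]3(C)C(=O)OC(OC(C)=O)[C@@H]13 | intermediate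
39 | key-step product (4R,5S,8R,9S,10S,13R,16R)-6-acetoxy-7-hydroxy-6,7-secokauran-19,6-olide 16,17-cyclic carbonate | C[C@@]1([C@@H]2CC[C@@H]4C[C@@]2(CO)C[C@]4(OC(=O)O5)C5)CCC[C@@]3(C)C(=O)OC(OC(C)=O)[C@@H]13 | intermediate
40 | 7-oxo analogue of 39 | C[C@@]1([C@@H]2CC[C@@H]4C[C@@]2(C=O)C[C@]4(OC(=O)O5)C5)CCC[C@@]3(C)C(=O)OC(OC(C)=O)[C@@H]13 | intermediate
41 | (4R,5S,8R,9S,10S,13R,16R)-16,17-dihydroxy-6,7-dioxo-6,7-secokauran-19-oic acid | C[C@@]1([C@@H]2CC[C@@H]3C[C@@]2(C=O)C[C@]3(O)CO)CCC[C@@](C)(C(=O)O)[C@H]1C=O | target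

**Step count and risks**

Total steps: 23. Longest linear sequence: 18 (steps 6–11, then 12–23).

Steps most likely to fail:

1. Step 21 (proposed new method). The opened epoxide may collapse by hydride shift from C7 or by proton loss before the vinyl group closes the ring, or the carbonate may capture the C13 cation before the C12 shift. The fallback uses known reactions and sets out from 37.
 - Ligand-accelerated dihydroxylation of the vinyl group (OsO4, NMO, (DHQD)2PHAL) should give the (13R)-diol F1 by the usual mnemonic.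
 - MsCl/Et3N gives the bis-mesylate F2.
 - MeAl(OC6H2-2,6-tBu2-4-Br)2 rearranges the spiro-epoxide to the C8 aldehyde F3 (Meinwald rearrangement).
 - KN(SiMe3)2 closes C8–C14 by intramolecular enolate alkylation of the primary mesylate (5-exo-tet), giving the bicyclo[3.2.1]octane F4 with the C13 mesylate exo and antiperiplanar to C16–C12.
 - Buffered solvolysis (2,6-lutidine, (CF3)2CHOH, 50 °C) then effects the Wagner–Meerwein shift of C12 with carbonate capture at C16 and returns to the route at 40.

2. Step 16. The doubly charged substrate may rearrange slowly, lose the allyl unit by fragmentation, or react through the chair with the oxyanion pseudo-axial, which would pair the opposite faces of C10 and C9. The fallback sets out from 28.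
 - Aminolysis with Me2AlNMe2 (from AlMe3 and Me2NH·HCl) gives the hydroxy dimethylamide F5, which cannot lactonise under base.
 - The classical mono-anionic oxy-Cope rearrangement (KH, 18-crown-6, THF) gives the aldehyde amide F6.
 - Dilute aqueous acetic acid in THF lets the aldehyde hydrate displace the neighbouring amide and returns to the route at 32.

3. Step 8. Facial selectivity may be poor, or methyl may transfer in place of vinyl. The fallback sets out from 16.
 - Racemic copper-catalysed addition of 17 (CuBr·SMe2, TMSCl, THF, −78 °C, then dilute acid) gives the racemic ketone F7.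
 - Resolution by chromatography on a chiral stationary phase returns to the route at 19.

**Further compounds**

F1 | step 21 | (13R)-13,14-diol from dihydroxylation of the vinyl group of 37 | C[C@@]1([C@@H]2CC[C@](COC(=O)OC(C)(C)C)([C@@H](O)CO)C[C@]24CO4)CCC[C@@]3(C)C(=O)OC(OC(C)=O)[C@@H]13
F2 | step 21 | 13,14-bis-mesylate of F1 | C[C@@]1([C@@H]2CC[C@](COC(=O)OC(C)(C)C)([C@@H](OS(C)(=O)=O)COS(C)(=O)=O)C[C@]24CO4)CCC[C@@]3(C)C(=O)OC(OC(C)=O)[C@@H]13
F3 | step 21 | C8 aldehyde from epoxide rearrangement of F2 (C8 epimers) | C[C@@]1([C@@H]2CC[C@](COC(=O)OC(C)(C)C)([C@@H](OS(C)(=O)=O)COS(C)(=O)=O)CC2C=O)CCC[C@@]3(C)C(=O)OC(OC(C)=O)[C@@H]13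
F4 | step 21 | bicyclo[3.2.1]octane with C8–C14 bond, C7 aldehyde on C8 and exo C13 mesylate | C[C@@]1([C@@H]2CC[C@@]4(COC(=O)OC(C)(C)C)C[C@]2(C=O)C[C@@H]4OS(C)(=O)=O)CCC[C@@]3(C)C(=O)OC(OC(C)=O)[C@@H]13
F5 | step 16 | (4R,6R,16R)-hydroxy N,N-dimethylamide from aminolysis of 28 | CN(C)C(=O)[C@]1(C)CCCC(C)=C1[C@H](O)CC2=CCC[C@](CO[Si](C)(C)C(C)(C)C)(C=C)C2
F6 | step 16 | C6 aldehyde C19 dimethylamide after oxy-Cope rearrangement | C[C@@]1([C@@H]2CC[C@](CO[Si](C)(C)C(C)(C)C)(C=C)CC2=C)CCC[C@@](C)(C(=O)N(C)C)[C@H]1C=O
F7 | step 8 | racemic 3-({[tert-butyl(dimethyl)silyl]oxy}methyl)-3-ethenylcyclohexan-1-one | C=CC1(CO[Si](C)(C)C(C)(C)C)CCCC(=O)C1
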